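## Analysis of the target

Compound 30 is a trans-fused octalin. Ring A is the cyclohexane C6–C7–C8–C9–C10–C11 and ring B is the cyclohexene C2–C3–C4=C5–C6–C11. The quaternary C2 carries a methyl group and, through the ketone C1, an enolised pyrrolidine-2,4-dione (ring C: N1', C2', C3', C4', C5') with the 1-hydroxyethyl group C6'–C7' of L-threonine (5'S,6'R), and C3 carries the (E,E)-pentadienyl chain C12–C16.

Take α as the face of H6 and β as the face of H11. The five decalin centres (2R,3R,6R,8R,11S) then read: acyl group β and equatorial, 2-methyl α and axial, dienyl chain α and pseudoequatorial (H3 β), 8-methyl α and therefore axial on ring A.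

Two of these relations are unusual and decide the strategy. H3 and H6 stand trans across C4=C5, and the 8-methyl group is axial, so the core is not the adduct of an all-E polyene folding through a chair-like tether.

The feature that is exploited is the array carbonyl–C2–C3–C4=C5 inside ring B, a γ,δ-unsaturated carbonyl unit (Claisen retron). Either one-carbon substituent of C2 can play the carbonyl: C1, which is trans to the dienyl chain, or the carbon of the 2-methyl group, which is cis to it.

The vicinal pair C2 (quaternary) and C3 (tertiary, doubly allylic) is wedged between the ring fusion and the side chain. It is the hardest part to build, and it makes C1 a very hindered carbonyl group.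

The sensitive groups are the conjugated diene, the skipped C3–H, the acidic and metal-binding tricarbonyl of ring C, the base-labile C5' and the free β-hydroxyl group. Ring C therefore comes last, and strong acid, hydrogenation and hydroboration are excluded once the polyene is in place.

## Retrosynthetic reasoning

**Ring C.** 30 is cut at C3'–C4' (Lacey–Dieckmann retron) to β-ketoamide 29. 29 is cut at N1'–C2' to acylketene 28 and amino ester 27, and 28 is stored as adduct 26 of acid 23 with 24. The cut is made here because ring C is the most labile part. The acylketene route also needs only one attack at the hindered C1 carbonyl, in 23 → 26.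

**The 2-methyl group.** Acid 23 comes from tert-butyl ester 21, and the axial methyl group of 21 is traced back through aldehyde 19 to the carboxyl group of half-ester 17. This exchange of roles costs two steps. It turns the carbon that is cis to the dienyl chain into the carbonyl of the Claisen retron, and that is the only assignment a ring-bound [3,3] shift with an E-alkene can deliver.

**Ring B (key cut).** 17 is cut at C2–C3 with re-formation of a C5–O bond: 17 ⇐ 16 ⇐ 15 ⇐ 14. The forward reaction is an Ireland–Claisen ring contraction of a trans-fused δ-lactone. It closes ring B, makes the quaternary C2 and the tertiary C3 together, and places C4=C5.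

- All of this stereochemical information is drawn from one carbinol centre (C5) and one alkene geometry.
- In the boat that the ring enforces, the E-substituent of C3 ends cis to the former lactone carbonyl.
- Keeping the lactone carbonyl as C1 would therefore need a Z-trienyl arm on the equatorial C5 epimer. That arm can react only after a boat flip of the lactone, and it points at C10.
- The chosen axial, all-E arm reacts from the ground-state conformer.

**C1 and the lactone.** 14 is cut at C1–C2 to lactone 13, so that C1 arrives as an ester on the α-carbon. 13 is opened to hydroxy ester 12, and 12 is cut at C4–C5 to aldehyde 9 and trienyl iodide 11. The whole polyene then arrives in one convergent, ester-tolerant coupling that also creates C5. Iodide 11 comes from dienal 10 by one-carbon olefination.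

**Ring A.** Aldehyde 9 comes from vinyl compound 8, 8 from ketone 6 by removal of the C10 oxygen, and 6 from enone 1, vinyl donor 2 and bromo ester 4 through 3 and 5. An axial methyl group cannot be expected from any cyclisation that forms ring A. It is secured instead on a preformed ring, where conjugate addition trans to the methyl group of 1 and alkylation trans to the new vinyl group give exactly the C6/C8/C11 triad.

## Alternatives that were turned down

Alternative 1: cut C2–C3 and C6–C11 together, the textbook intramolecular Diels–Alder reaction. Pentaenal A1 would cyclise to decalin aldehyde A2, followed by chain extension and Lacey–Dieckmann closure.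
- Suprafacial addition to an E,E-diene forces H3 and H6 cis, and the chair-like tether puts the 8-methyl group equatorial. A2 therefore differs from the required core at C2, C6 and C11.
- A Z-configured C3=C4 bond would repair only the H3/H6 relation. A terminal Z-diene resists the s-cis form, and in the tetraene it creates a cis-hexatriene prone to 6π electrocyclisation.
- The facial bias set by C8 would still oppose the target.

Alternative 2: cut C2–C11 and C4=C5, a Michael addition and aldol condensation of enal A3 with β-keto ester A4 to give octalone A5.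
- The polarity is ideal and C1 and the 2-methyl group arrive in their final roles.
- The Michael step is reversible and drains to the isomer with the 8-methyl group equatorial.
- Nothing decides which of methyl and ester becomes axial at C2.
- C3 arrives as a ketone next to a quaternary centre. About five further steps and a β-face hydrogen delivery would be needed to turn it into the CH–dienyl unit.

Alternative 3: cut C4=C5 by ring-closing metathesis after an open-chain Ireland–Claisen rearrangement for C2–C3. Trienyl ester A6 would give acid A7, which the second-generation Grubbs catalyst would close.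
- A chair transition state would allow the natural assignment of C1.
- The geometry of the tetrasubstituted ketene acetal (methyl against cyclohexyl) and its π-face relative to C11 are both uncontrolled, so up to four diastereomers compete.
- The metathesis catalyst meets a conjugated diene.
- Ring closure and stereocontrol are spread over two steps instead of one.

Key step: step 8

Assumption: 30 is written as the 4'-enol tautomer of the given SMILES, which equilibrates freely with its other enol forms, and enone 1 is taken as a purchasable enantiopure building block.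

Step 1
Reactants: 1 (S)-5-methylcyclohex-2-en-1-one; 2 vinylmagnesium bromide
Product: 3 {[(3R,5S)-3-ethenyl-5-methylcyclohex-1-en-1-yl]oxy}trimethylsilane
Conditions: CuBr·SMe2 (cat.), Me3SiCl, DMPU, THF, −78 °C
Reagents that add atoms: chlorotrimethylsilane C[Si](C)(C)Cl
Why: Copper-catalysed conjugate addition accelerated and trapped by the chlorosilane; axial attack on the half-chair of 1 that keeps the methyl group pseudoequatorial should place the vinyl group (its inner carbon is C5) trans to the 8-methyl group and so set C6, while the silyl enol ether stores the enolate regiochemistry at C11.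

Step 2
Reactants: 3 {[(3R,5S)-3-ethenyl-5-methylcyclohex-1-en-1-yl]oxy}trimethylsilane; 4 methyl bromoacetate
Product: 6 methyl 2-[(1R,2R,4S)-2-ethenyl-4-methyl-6-oxocyclohexyl]acetate, via lithium enolate 5 (not isolated)
Conditions: MeLi, THF, 0 °C; then 4, DMPU, −78 to −30 °C
Reagents that add atoms: none
Why: MeLi cleaves the Si–O bond to the regiodefined enolate 5, and its SN2 alkylation by the reactive α-bromo ester should occur anti to the neighbouring vinyl group, which sets C11 trans to C6; the CH2 of 4 becomes C2 and its carbonyl carbon the later 2-methyl carbon.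

Step 3
Reactants: 6 methyl 2-[(1R,2R,4S)-2-ethenyl-4-methyl-6-oxocyclohexyl]acetate
Product: 8 methyl 2-[(1R,2R,4R)-2-ethenyl-4-methylcyclohexyl]acetate, via tosylhydrazone 7 (not isolated)
Conditions: TsNHNH2, MeOH, 23 °C; then catecholborane, CHCl3, −10 °C; NaOAc·3H2O, reflux
Reagents that add atoms: none
Why: Tosylhydrazone reduction (Caglioti type): hydride transfer to C=N, loss of sulfinate and then of N2 from the diazene leave a CH2 group at C10 under almost neutral conditions, so that C11 next to the former ketone, the ester and the vinyl group (inert to uncatalysed catecholborane in the cold) should survive.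

Step 4
Reactants: 8 methyl 2-[(1R,2R,4R)-2-ethenyl-4-methylcyclohexyl]acetate
Product: 9 methyl 2-[(1R,2S,4R)-2-formyl-4-methylcyclohexyl]acetate
Conditions: O3, CH2Cl2, −78 °C; PPh3, −78 to 23 °C
Reagents that add atoms: ozone [O-][O+]=O
Why: Ozonolysis of the only C=C bond with a neutral reductive work-up; the aldehyde carbon is C5 and the epimerisable centre C6 sees neither acid nor base.

Step 5
Reactants: 10 (2E,4E)-hexa-2,4-dienal
Product: 11 (1E,3E,5E)-1-iodohepta-1,3,5-triene
Conditions: CHI3, CrCl2, THF–dioxane, 0 °C, dark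
Reagents that add atoms: iodoform IC(I)I
Why: Takai olefination: the geminal dichromium reagent from CHI3 adds to the aldehyde and eliminates anti, which should give the E-iodoalkene; the iodoform carbon becomes C4 and the aldehyde carbon C3.

Step 6
Reactants: 9 methyl 2-[(1R,2S,4R)-2-formyl-4-methylcyclohexyl]acetate; 11 (1E,3E,5E)-1-iodohepta-1,3,5-triene
Product: 13 (1S,4aR,7R,8aS)-1-[(1E,3E,5E)-hepta-1,3,5-trien-1-yl]-7-methyloctahydro-3H-isochromen-3-one, via hydroxy ester 12 (not isolated)
Conditions: CrCl2, NiCl2 (cat.), DMF, 23 °C; aqueous work-up; DBU (cat.), toluene, 50 °C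
Reagents that add atoms: none
Why: Nozaki–Hiyama–Kishi coupling: the alkenylchromium reagent keeps the E,E,E geometry and ignores the ester; Felkin–Anh attack anti to the branched C11 should give the (S)-carbinol C5, and amidine-catalysed lactonisation of 12 closes the trans-fused δ-lactone in which the trienyl arm is axial (β); the C5 epimer is removed by chromatography.

Step 7
Reactants: 13 (1S,4aR,7R,8aS)-1-[(1E,3E,5E)-hepta-1,3,5-trien-1-yl]-7-methyloctahydro-3H-isochromen-3-one
Product: 14 tert-butyl (1S,4R,4aS,7R,8aS)-1-[(1E,3E,5E)-hepta-1,3,5-trien-1-yl]-7-methyl-3-oxooctahydro-1H-isochromene-4-carboxylate (labile at C2, drawn as the equatorial ester)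
Conditions: LiN(SiMe3)2 (2.2 equiv), THF, −78 °C; (tBuOCO)2O, −78 to −20 °C; aq NH4Cl
Reagents that add atoms: di-tert-butyl dicarbonate CC(C)(C)OC(=O)OC(=O)OC(C)(C)C
Why: Claisen-type C-acylation after deprotonation at C2; the second equivalent of base stores the more acidic product as its enolate and prevents double acylation, the new carbonyl carbon is C1, and the configuration at C2 is of no consequence because it is planarised in step 8.

Step 8
Reactants: 14 tert-butyl (1S,4R,4aS,7R,8aS)-1-[(1E,3E,5E)-hepta-1,3,5-trien-1-yl]-7-methyl-3-oxooctahydro-1H-isochromene-4-carboxylate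
Product: 17 (1R,2R,4aR,6R,8aS)-1-(tert-butoxycarbonyl)-6-methyl-2-[(1E,3E)-penta-1,3-dien-1-yl]-1,2,4a,5,6,7,8,8a-octahydronaphthalene-1-carboxylic acid, via silyl ketene acetal 15 (not isolated), via trimethylsilyl ester 16 (not isolated)
Conditions: NaN(SiMe3)2, Me3SiCl, THF, −78 to 0 °C; solvent change and filtration; toluene, 100 °C; then citric acid, THF–H2O, 23 °C
Reagents that add atoms: none
Why: O-silylation of the malonate-type enolate gives ketene acetal 15 (silyl shift between the two carbonyl oxygens keeps the reactive isomer available), whose units C2=C(OSi)–O and C5–C4=C3 form the six-atom array of an Ireland–Claisen rearrangement; the closest known reaction type is the ring-contracting ester-enolate Claisen rearrangement of 6-alkenyl δ-lactones to cyclohexenecarboxylic acids. Ring B closes by formation of C2–C3 while C5–O breaks, a six-membered lactone to six-membered carbocycle contraction that can only pass through a boat-like transition state shaped like bicyclo[2.2.2]octane. The new C4=C5 bond is cis because it lies in the ring, and its position is fixed by the mechanism. C2: the trienyl arm sits on the β face of the lactone (axial at C5), so C3 can reach only the β face of C2, which turns the former lactone carbonyl to the α (axial) side and the tert-butyl ester to the β (equatorial) side. C3: in a boat the substituent that is E on C3=C4 ends cis to the former lactone carbonyl, so the dienyl chain becomes α and pseudoequatorial, trans to the ester and with H3 trans to H6. C6, C8 and C11 are spectators, the C5–C6–C11–C2 torsion that the trans fusion demands is much the same in 15 and in 16, and the axial arm reacts from the ground-state half-chair without a ring flip. The step needs the [3,3] shift to outrun heterolysis of the trienylic C5–O bond, which the salt-free and acid-free thermolysis should secure, and the tert-butyl ester offers no second allyl unit, so only one sigmatropic path exists. Mild acid then frees 17 from silyl ester 16 well below the temperature at which a malonic half-ester decarboxylates.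

Step 9
Reactants: 17 (1R,2R,4aR,6R,8aS)-1-(tert-butoxycarbonyl)-6-methyl-2-[(1E,3E)-penta-1,3-dien-1-yl]-1,2,4a,5,6,7,8,8a-octahydronaphthalene-1-carboxylic acid
Product: 19 tert-butyl (1R,2R,4aR,6R,8aS)-1-formyl-6-methyl-2-[(1E,3E)-penta-1,3-dien-1-yl]-1,2,4a,5,6,7,8,8a-octahydronaphthalene-1-carboxylate, via acid chloride 18 (not isolated)
Conditions: 1-chloro-N,N,2-trimethylprop-1-en-1-amine, CH2Cl2, 0 °C; then LiAlH(OtBu)3, THF, −78 °C
Reagents that add atoms: none
Why: The α-chloroenamine turns the acid into acid chloride 18 without free HCl (no α-hydrogen, hence no ketene), and the bulky alkoxyaluminium hydride reduces an acyl chloride to the aldehyde stage at low temperature while the tert-butyl ester and the alkenes stay inert.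

Step 10
Reactants: 19 tert-butyl (1R,2R,4aR,6R,8aS)-1-formyl-6-methyl-2-[(1E,3E)-penta-1,3-dien-1-yl]-1,2,4a,5,6,7,8,8a-octahydronaphthalene-1-carboxylate
Product: 21 tert-butyl (1R,2R,4aR,6R,8aS)-1,6-dimethyl-2-[(1E,3E)-penta-1,3-dien-1-yl]-1,2,4a,5,6,7,8,8a-octahydronaphthalene-1-carboxylate, via tosylhydrazone 20 (not isolated)
Conditions: TsNHNH2, MeOH, 23 °C; then catecholborane, CHCl3, −10 °C; NaOAc·3H2O, reflux
Reagents that add atoms: none
Why: Second tosylhydrazone reduction (Caglioti type): CHO becomes the axial 2-methyl group with no change at C2; the diazene is not allylic, so no alkene transposition can occur.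

Step 11
Reactants: 21 tert-butyl (1R,2R,4aR,6R,8aS)-1,6-dimethyl-2-[(1E,3E)-penta-1,3-dien-1-yl]-1,2,4a,5,6,7,8,8a-octahydronaphthalene-1-carboxylate
Product: 23 (1R,2R,4aR,6R,8aS)-1,6-dimethyl-2-[(1E,3E)-penta-1,3-dien-1-yl]-1,2,4a,5,6,7,8,8a-octahydronaphthalene-1-carboxylic acid, via trimethylsilyl ester 22 (not isolated)
Conditions: Me3SiOTf, 2,6-lutidine, CH2Cl2, 0 °C; then H2O
Reagents that add atoms: none
Why: The silyl triflate activates the ester carbonyl oxygen, isobutene is lost by an E1 path that does not depend on access to the hindered carbonyl carbon, and lutidine keeps the medium free of acid that could protonate the diene; water cleaves silyl ester 22.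

Step 12
Reactants: 23 (1R,2R,4aR,6R,8aS)-1,6-dimethyl-2-[(1E,3E)-penta-1,3-dien-1-yl]-1,2,4a,5,6,7,8,8a-octahydronaphthalene-1-carboxylic acid; 24 2,2-dimethyl-1,3-dioxane-4,6-dione (Meldrum's acid)
Product: 26 5-[hydroxy{(1R,2R,4aR,6R,8aS)-1,6-dimethyl-2-[(1E,3E)-penta-1,3-dien-1-yl]-1,2,4a,5,6,7,8,8a-octahydronaphthalen-1-yl}methylidene]-2,2-dimethyl-1,3-dioxane-4,6-dione, via acid chloride 25 (not isolated)
Conditions: 1-chloro-N,N,2-trimethylprop-1-en-1-amine, CH2Cl2, 0 °C; then 24, pyridine, DMAP (cat.), 0 to 23 °C
Reagents that add atoms: none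
Why: C-acylation of the cyclic malonate 24 by acid chloride 25 under nucleophilic catalysis, the standard entry to β-keto acid derivatives; the enolised adduct 26 is a stable store of the acylketene.

Step 13
Reactants: 26 5-[hydroxy{(1R,2R,4aR,6R,8aS)-1,6-dimethyl-2-[(1E,3E)-penta-1,3-dien-1-yl]-1,2,4a,5,6,7,8,8a-octahydronaphthalen-1-yl}methylidene]-2,2-dimethyl-1,3-dioxane-4,6-dione; 27 methyl L-threoninate hydrochloride
Product: 29 methyl N-{3-[(1R,2R,4aR,6R,8aS)-1,6-dimethyl-2-[(1E,3E)-penta-1,3-dien-1-yl]-1,2,4a,5,6,7,8,8a-octahydronaphthalen-1-yl]-3-oxopropanoyl}-L-threoninate, via acylketene 28 (not isolated)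
Conditions: Et3N, toluene, 90 °C
Reagents that add atoms: none
Why: Thermal retro-[4+2] fragmentation of 26 gives acylketene 28, whose unhindered ketene carbon should be captured faster by the amine than by the secondary hydroxyl group of the liberated amino ester, so that no further attack at C1 is needed.

Step 14
Reactants: 29 methyl N-{3-[(1R,2R,4aR,6R,8aS)-1,6-dimethyl-2-[(1E,3E)-penta-1,3-dien-1-yl]-1,2,4a,5,6,7,8,8a-octahydronaphthalen-1-yl]-3-oxopropanoyl}-L-threoninate
Product: 30 (5S)-3-{[(1R,2R,4aR,6R,8aS)-1,6-dimethyl-2-[(1E,3E)-penta-1,3-dien-1-yl]-1,2,4a,5,6,7,8,8a-octahydronaphthalen-1-yl]carbonyl}-4-hydroxy-5-[(1R)-1-hydroxyethyl]-1,5-dihydro-2H-pyrrol-2-one (CNP0298257.3)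
Conditions: NaOMe, MeOH, 23 °C; then 1 M HCl
Reagents that add atoms: none
Why: Lacey–Dieckmann cyclisation: the 1,3-dicarbonyl carbon C3' attacks the ester carbonyl (5-exo-trig), the product is stored as its stabilised anion, which shields C5' and the β-hydroxyl group from further base, and acidification frees 30; short contact with base should keep 5'S.

## Compound list

1 | (S)-5-methylcyclohex-2-en-1-one | O=C1C=CC[C@H](C)C1 | starting material
2 | vinylmagnesium bromide | C=C[Mg]Br | starting material
3 | {[(3R,5S)-3-ethenyl-5-methylcyclohex-1-en-1-yl]oxy}trimethylsilane | C=C[C@H]1C[C@H](C)CC(O[Si](C)(C)C)=C1 | intermediate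
4 | methyl bromoacetate | COC(=O)CBr | starting material
5 | lithium (3R,5S)-3-ethenyl-5-methylcyclohex-1-en-1-olate | [Li+].C=C[C@H]1C[C@H](C)CC([O-])=C1 | intermediate
6 | methyl 2-[(1R,2R,4S)-2-ethenyl-4-methyl-6-oxocyclohexyl]acetate | C=C[C@H]1C[C@H](C)CC(=O)[C@@H]1CC(=O)OC | intermediate
7 | N-tosylhydrazone of 6 | C=C[C@H]1C[C@H](C)CC(=NNS(=O)(=O)c2ccc(C)cc2)[C@@H]1CC(=O)OC | intermediate
8 | methyl 2-[(1R,2R,4R)-2-ethenyl-4-methylcyclohexyl]acetate | C=C[C@H]1C[C@H](C)CC[C@@H]1CC(=O)OC | intermediate
9 | methyl 2-[(1R,2S,4R)-2-formyl-4-methylcyclohexyl]acetate | O=C[C@H]1C[C@H](C)CC[C@@H]1CC(=O)OC | intermediate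
10 | (2E,4E)-hexa-2,4-dienal | C/C=C/C=C/C=O | starting material
11 | (1E,3E,5E)-1-iodohepta-1,3,5-triene | C/C=C/C=C/C=C/I | intermediate
12 | methyl 2-{(1R,2S,4R)-2-[(1S,2E,4E,6E)-1-hydroxyocta-2,4,6-trien-1-yl]-4-methylcyclohexyl}acetate | C/C=C/C=C/C=C/[C@H](O)[C@H]1C[C@H](C)CC[C@@H]1CC(=O)OC | intermediate
13 | (1S,4aR,7R,8aS)-1-[(1E,3E,5E)-hepta-1,3,5-trien-1-yl]-7-methyloctahydro-3H-isochromen-3-one | C/C=C/C=C/C=C/[C@@H]1OC(=O)C[C@H]2CC[C@@H](C)C[C@H]12 | intermediate
14 | tert-butyl (1S,4R,4aS,7R,8aS)-1-[(1E,3E,5E)-hepta-1,3,5-trien-1-yl]-7-methyl-3-oxooctahydro-1H-isochromene-4-carboxylate | C/C=C/C=C/C=C/[C@@H]1OC(=O)[C@H](C(=O)OC(C)(C)C)[C@H]2CC[C@@H](C)C[C@H]12 | intermediate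
15 | tert-butyl (1S,4aS,7R,8aS)-1-[(1E,3E,5E)-hepta-1,3,5-trien-1-yl]-7-methyl-3-[(trimethylsilyl)oxy]-4a,5,6,7,8,8a-hexahydro-1H-isochromene-4-carboxylate | C/C=C/C=C/C=C/[C@@H]1OC(O[Si](C)(C)C)=C(C(=O)OC(C)(C)C)[C@H]2CC[C@@H](C)C[C@H]12 | intermediate
16 | trimethylsilyl ester of 17 | C/C=C/C=C/[C@@H]1C=C[C@H]2C[C@H](C)CC[C@@H]2[C@@]1(C(=O)O[Si](C)(C)C)C(=O)OC(C)(C)C | intermediate
17 | (1R,2R,4aR,6R,8aS)-1-(tert-butoxycarbonyl)-6-methyl-2-[(1E,3E)-penta-1,3-dien-1-yl]-1,2,4a,5,6,7,8,8a-octahydronaphthalene-1-carboxylic acid | C/C=C/C=C/[C@@H]1C=C[C@H]2C[C@H](C)CC[C@@H]2[C@@]1(C(=O)O)C(=O)OC(C)(C)C | intermediate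
18 | acid chloride of 17 | C/C=C/C=C/[C@@H]1C=C[C@H]2C[C@H](C)CC[C@@H]2[C@@]1(C(=O)Cl)C(=O)OC(C)(C)C | intermediate
19 | tert-butyl (1R,2R,4aR,6R,8aS)-1-formyl-6-methyl-2-[(1E,3E)-penta-1,3-dien-1-yl]-1,2,4a,5,6,7,8,8a-octahydronaphthalene-1-carboxylate | C/C=C/C=C/[C@@H]1C=C[C@H]2C[C@H](C)CC[C@@H]2[C@@]1(C=O)C(=O)OC(C)(C)C | intermediate
20 | N-tosylhydrazone of 19 | C/C=C/C=C/[C@@H]1C=C[C@H]2C[C@H](C)CC[C@@H]2[C@@]1(C=NNS(=O)(=O)c1ccc(C)cc1)C(=O)OC(C)(C)C | intermediate
21 | tert-butyl (1R,2R,4aR,6R,8aS)-1,6-dimethyl-2-[(1E,3E)-penta-1,3-dien-1-yl]-1,2,4a,5,6,7,8,8a-octahydronaphthalene-1-carboxylate | C/C=C/C=C/[C@@H]1C=C[C@H]2C[C@H](C)CC[C@@H]2[C@@]1(C)C(=O)OC(C)(C)C | intermediate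
22 | trimethylsilyl ester of 23 | C/C=C/C=C/[C@@H]1C=C[C@H]2C[C@H](C)CC[C@@H]2[C@@]1(C)C(=O)O[Si](C)(C)C | intermediate
23 | (1R,2R,4aR,6R,8aS)-1,6-dimethyl-2-[(1E,3E)-penta-1,3-dien-1-yl]-1,2,4a,5,6,7,8,8a-octahydronaphthalene-1-carboxylic acid | C/C=C/C=C/[C@@H]1C=C[C@H]2C[C@H](C)CC[C@@H]2[C@@]1(C)C(=O)O | intermediate
24 | 2,2-dimethyl-1,3-dioxane-4,6-dione (Meldrum's acid) | CC1(C)OC(=O)CC(=O)O1 | starting material
25 | acid chloride of 23 | C/C=C/C=C/[C@@H]1C=C[C@H]2C[C@H](C)CC[C@@H]2[C@@]1(C)C(=O)Cl | intermediate
26 | 5-[hydroxy{(1R,2R,4aR,6R,8aS)-1,6-dimethyl-2-[(1E,3E)-penta-1,3-dien-1-yl]-1,2,4a,5,6,7,8,8a-octahydronaphthalen-1-yl}methylidene]-2,2-dimethyl-1,3-dioxane-4,6-dione | C/C=C/C=C/[C@@H]1C=C[C@H]2C[C@H](C)CC[C@@H]2[C@@]1(C)C(O)=C1C(=O)OC(C)(C)OC1=O | intermediate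
27 | methyl L-threoninate hydrochloride | COC(=O)[C@H]([C@@H](C)O)N.Cl | starting material
28 | acylketene from 26 | C/C=C/C=C/[C@@H]1C=C[C@H]2C[C@H](C)CC[C@@H]2[C@@]1(C)C(=O)C=C=O | intermediate
29 | methyl N-{3-[(1R,2R,4aR,6R,8aS)-1,6-dimethyl-2-[(1E,3E)-penta-1,3-dien-1-yl]-1,2,4a,5,6,7,8,8a-octahydronaphthalen-1-yl]-3-oxopropanoyl}-L-threoninate | C/C=C/C=C/[C@@H]1C=C[C@H]2C[C@H](C)CC[C@@H]2[C@@]1(C)C(=O)CC(=O)N[C@@H]([C@@H](C)O)C(=O)OC | intermediate
30 | (5S)-3-{[(1R,2R,4aR,6R,8aS)-1,6-dimethyl-2-[(1E,3E)-penta-1,3-dien-1-yl]-1,2,4a,5,6,7,8,8a-octahydronaphthalen-1-yl]carbonyl}-4-hydroxy-5-[(1R)-1-hydroxyethyl]-1,5-dihydro-2H-pyrrol-2-one | C/C=C/C=C/[C@@H]1C=C[C@H]2C[C@H](C)CC[C@@H]2[C@@]1(C)C(=O)C1=C(O)[C@H]([C@@H](C)O)NC1=O | target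

## Step count and least certain steps

Total step count: 14. Longest linear sequence: 13 (steps 1–4 and 6–14). Step 5 is a one-step branch.

**Step 8 (key step).** The push–pull ketene acetal 15 is less electron-rich than a simple one, so the [3,3] shift may be slow. Heterolysis of the trienylic C5–O bond (with elimination or loss of the C5 information), or desilylation followed by decarboxylation, could then take over.

The fallback sets out from 13 and comes back at 17. It separates ring closure from the making of the quaternary centre.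
- 13 itself is O-silylated (LiN(iPr)2, Me3SiCl) and rearranged as the unstabilised, more reactive ketene acetal through the same boat. This gives (1S,2R,4aR,6R,8aS)-6-methyl-2-[(1E,3E)-penta-1,3-dien-1-yl]-1,2,4a,5,6,7,8,8a-octahydronaphthalene-1-carboxylic acid F1, with C3 already correct and the carboxyl group α.
- Double deprotonation of F1 and tert-butoxycarbonylation of the enediolate follow. The electrophile should enter from the equatorial β face that exocyclic cyclohexanecarboxylate enolates prefer, which gives 17.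

**Step 6.** Facial selectivity at the aldehyde may be poor, because C7 and C11 differ only in branching. Some epimerisation at C6 may also occur before the coupling.

The fallback sets out from 9 and 11 and comes back at 13. It corrects C5 by inversion instead of by addition control.
- The unwanted lactone (1R,4aR,7R,8aS)-1-[(1E,3E,5E)-hepta-1,3,5-trien-1-yl]-7-methyloctahydro-3H-isochromen-3-one F2 is separated.
- F2 is opened with LiOH to 2-{(1R,2S,4R)-2-[(1R,2E,4E,6E)-1-hydroxyocta-2,4,6-trien-1-yl]-4-methylcyclohexyl}acetic acid F3.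
- F3 is closed again by an intramolecular Mitsunobu reaction (PPh3, diisopropyl azodicarboxylate) with inversion at C5.

**Step 12.** Acyl transfer from the very hindered acid chloride 25 to the carbon of 24 may be blocked, so that 25 persists or only O-acylation takes place.

The fallback sets out from 21 and comes back at 29. It replaces attack on an acyl derivative by addition to an aldehyde.
- iBu2AlH reduces 21 to [(1R,2R,4aR,6R,8aS)-1,6-dimethyl-2-[(1E,3E)-penta-1,3-dien-1-yl]-1,2,4a,5,6,7,8,8a-octahydronaphthalen-1-yl]methanol F4.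
- Dess–Martin oxidation gives the corresponding carbaldehyde F5.
- The lithium enolate of S-tert-butyl thioacetate adds to F5 to give β-hydroxy thioester F6.
- A second Dess–Martin oxidation gives β-keto thioester F7.
- AgOCOCF3 promotes the aminolysis of F7 by 27 and Et3N to 29.

**Step 14.** Closure may be slow from the preferred amide rotamer. That would prolong contact with methoxide and allow epimerisation at C5' or β-elimination of the unprotected hydroxyl group.

The fallback sets out from 23 and comes back at 30. It builds ring C before the acylation.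
- The building block is tert-butyl (2S)-2-[(1R)-1-{[tert-butyl(dimethyl)silyl]oxy}ethyl]-3,5-dioxopyrrolidine-1-carboxylate F8. It is made by condensing the correspondingly protected amino acid with 24, followed by thermal ring closure.
- F8 is O-acylated by 23 (carbodiimide, excess DMAP) and rearranged in the same pot to the 3-acyl derivative F9.
- Trifluoroacetic acid and then HF·pyridine remove both protecting groups.

## Further compounds

F1 | step 8 | (1S,2R,4aR,6R,8aS)-6-methyl-2-[(1E,3E)-penta-1,3-dien-1-yl]-1,2,4a,5,6,7,8,8a-octahydronaphthalene-1-carboxylic acid | C/C=C/C=C/[C@@H]1C=C[C@H]2C[C@H](C)CC[C@@H]2[C@@H]1C(=O)O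
F2 | step 6 | (1R,4aR,7R,8aS)-1-[(1E,3E,5E)-hepta-1,3,5-trien-1-yl]-7-methyloctahydro-3H-isochromen-3-one | C/C=C/C=C/C=C/[C@H]1OC(=O)C[C@H]2CC[C@@H](C)C[C@H]12
F3 | step 6 | 2-{(1R,2S,4R)-2-[(1R,2E,4E,6E)-1-hydroxyocta-2,4,6-trien-1-yl]-4-methylcyclohexyl}acetic acid | C/C=C/C=C/C=C/[C@@H](O)[C@H]1C[C@H](C)CC[C@@H]1CC(=O)O
F4 | step 12 | [(1R,2R,4aR,6R,8aS)-1,6-dimethyl-2-[(1E,3E)-penta-1,3-dien-1-yl]-1,2,4a,5,6,7,8,8a-octahydronaphthalen-1-yl]methanol | C/C=C/C=C/[C@@H]1C=C[C@H]2C[C@H](C)CC[C@@H]2[C@@]1(C)CO
F5 | step 12 | (1R,2R,4aR,6R,8aS)-1,6-dimethyl-2-[(1E,3E)-penta-1,3-dien-1-yl]-1,2,4a,5,6,7,8,8a-octahydronaphthalene-1-carbaldehyde | C/C=C/C=C/[C@@H]1C=C[C@H]2C[C@H](C)CC[C@@H]2[C@@]1(C)C=O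
F6 | step 12 | S-tert-butyl 3-hydroxy-3-[(1R,2R,4aR,6R,8aS)-1,6-dimethyl-2-[(1E,3E)-penta-1,3-dien-1-yl]-1,2,4a,5,6,7,8,8a-octahydronaphthalen-1-yl]propanethioate (either carbinol epimer) | C/C=C/C=C/[C@@H]1C=C[C@H]2C[C@H](C)CC[C@@H]2[C@@]1(C)C(O)CC(=O)SC(C)(C)C
F7 | step 12 | S-tert-butyl 3-[(1R,2R,4aR,6R,8aS)-1,6-dimethyl-2-[(1E,3E)-penta-1,3-dien-1-yl]-1,2,4a,5,6,7,8,8a-octahydronaphthalen-1-yl]-3-oxopropanethioate | C/C=C/C=C/[C@@H]1C=C[C@H]2C[C@H](C)CC[C@@H]2[C@@]1(C)C(=O)CC(=O)SC(C)(C)C
F8 | step 14 | tert-butyl (2S)-2-[(1R)-1-{[tert-butyl(dimethyl)silyl]oxy}ethyl]-3,5-dioxopyrrolidine-1-carboxylate | CC(C)(C)OC(=O)N1C(=O)CC(=O)[C@@H]1[C@@H](C)O[Si](C)(C)C(C)(C)C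
F9 | step 14 | N-tert-butoxycarbonyl, O-tert-butyldimethylsilyl derivative of 30 | C/C=C/C=C/[C@@H]1C=C[C@H]2C[C@H](C)CC[C@@H]2[C@@]1(C)C(=O)C1=C(O)[C@H]([C@@H](C)O[Si](C)(C)C(C)(C)C)N(C(=O)OC(C)(C)C)C1=O
A1 | alternative 1 | (2E,6R,8E,10E,12E,14E)-2,6-dimethylhexadeca-2,8,10,12,14-pentaenal | C/C=C/C=C/C=C/C=C/C[C@H](C)CC/C=C(\C)C=O
A2 | alternative 1 | (1S,2R,4aS,6R,8aR)-1,6-dimethyl-2-[(1E,3E)-penta-1,3-dien-1-yl]-1,2,4a,5,6,7,8,8a-octahydronaphthalene-1-carbaldehyde | C/C=C/C=C/[C@@H]1C=C[C@@H]2C[C@H](C)CC[C@H]2[C@]1(C)C=O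
A3 | alternative 2 | (R)-5-methylcyclohex-1-ene-1-carbaldehyde | O=CC1=CCC[C@@H](C)C1
A4 | alternative 2 | methyl 2-methyl-3-oxobutanoate | COC(=O)C(C)C(C)=O
A5 | alternative 2 | methyl (1R,4aR,6R,8aS)-1,6-dimethyl-2-oxo-1,2,4a,5,6,7,8,8a-octahydronaphthalene-1-carboxylate | O=C1C=C[C@H]2C[C@H](C)CC[C@@H]2[C@@]1(C)C(=O)OC
A6 | alternative 3 | (2E,4E,6E)-octa-2,4,6-trien-1-yl 2-[(1S,2R,4R)-2-ethenyl-4-methylcyclohexyl]propanoate | C/C=C/C=C/C=C/COC(=O)C(C)[C@H]1CC[C@@H](C)C[C@@H]1C=C
A7 | alternative 3 | (4E,6E)-3-ethenyl-2-[(1S,2R,4R)-2-ethenyl-4-methylcyclohexyl]-2-methylocta-4,6-dienoic acid with the C2 and C3 configuration of 30 | C/C=C/C=C/[C@H](C=C)[C@](C)(C(=O)O)[C@H]1CC[C@@H](C)C[C@@H]1C=C
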